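Take a run at its late end: in the elm run at 12.0 min, Xi and Qi together stand at 80.9% of their charge.

| setting | alder | elm | ash | flask |
|---|---|---|---|---|
| Xi | 15 mM | 15 mM | 7.5 mM | 15 mM |
| Qi | 15 mM | 15 mM | 7.5 mM | 15 mM |
| Ux | 8.2 mM (fed, over 1.5 min) | 12 mM (fed, over 1.5 min) | 16.5 mM (fed, over 1.5 min) | 16.5 mM (fed, over 1.5 min) |
| Gy | 0.30 mM | 0.30 mM | 0.30 mM | 0.30 mM |
| remark | run made earlier | run made earlier | run made earlier |  |
| time |  |  |  | 20 min |

| run | time / min | Xi / % | Qi / % | Ym / % |
|---|---|---|---|---|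
| alder | 1.00 | 49.0 | 51.2 | 0 |
| alder | 1.50 | 49.8 | 49.3 | 1.3 |
| alder | 2.50 | 48.3 | 49.5 | 1.7 |
| alder | 4.00 | 48.3 | 49.8 | 1.6 |
| alder | 8.00 | 44.7 | 46.6 | 5.8 |
| alder | 12.0 | 43.7 | 45.7 | 8.1 |
| elm | 1.00 | 50.9 | 50.9 | 1.1 |
| elm | 1.50 | 49.5 | 51.9 | 0.8 |
| elm | 2.50 | 49.9 | 48.0 | 3.2 |
| elm | 4.00 | 47.7 | 49.5 | 4.5 |
| elm | 8.00 | 43.4 | 44.5 | 10.3 |
| elm | 12.0 | 39.6 | 41.3 | 16.1 |
| ash | 2.50 | 46.5 | 48.6 | 2.3 |
| ash | 5.00 | 43.6 | 43.5 | 9.2 |
| ash | 8.00 | 39.5 | 40.7 | 16.8 |
| ash | 10.0 | 37.2 | 40.6 | 16.9 |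
| ash | 12.0 | 35.5 | 36.8 | 21.4 |

(standard deviation of a reading: 1 percentage point)

- Wy is single-handed; Xi and Qi are mirror images of each other, charged as a racemate, each of them at the stated concentration
- the analysis behind the earlier runs scatters by 1 percentage point, standard deviation
- an excess is the difference of the two amounts in percent of their sum
- an excess is below zero if the other one leads

1. part of the Xi and Qi charged together that has reacted at 20 min
2. excess of Ym over Wu in the product at 20 min
3. excess of Qi over Xi among what is left of the two at 20 min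

Elm is the near neighbour of the flask: it has the same Xi, Qi and Gy, but its Ux charge is a fraction m of 0.400 of the Xi and Qi charge, where the flask has 0.550. So Ux is the limiting reagent in both .

Call s the fraction of Xi and Qi left and u the fraction of Ux left. If you take one Ux per Xi or Qi reacted, elm has u = 52.2%.

Now assume the rate goes as s times u. You can integrate that in closed form: ln(s/u) grows in a straight line with the time counted from the end of the feed, and its slope carries the gap g, the part of the Xi and Qi charge with no Ux to meet it. Elm has g = 0.600 and the flask g = 0.450.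

Elm gives 0.0694 min⁻¹. This is the pace, ln(s/u) divided by g and by the time, and it is a reading that carries the scatter.

Since s = r·u with r = 1.78, my reckoning for the flask at 20 min is c = 34.9%. At elm's last time, the flask's larger Ux charge puts it at 25.5% against elm's 19.1%. By this reckoning the product s·u stands at 20 min at a quarter of its first value, with c below the flask's ceiling of 55.0%.

The forecast says c = 36%, eP = 58% and eS = 2.5%; its eP rests on the reading that “Ym is about 79% of the total loss”. For the two excesses I hold no number of my own.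

The flask gives c = 35.3%, eP = 49.2% and eS = 1.22%.

    Ux + Wy + Qi → Wy + Wu (k = 69.0 M⁻² s⁻¹)
    Xi ⇌ Qi (k = 0.00520 s⁻¹)
    Ux + Wy + Xi → Wy + Ym (k = 210 M⁻² s⁻¹)
    Ux + Gy → Wy + Ze (k = 1.10 M⁻¹ s⁻¹)
    Ux → Uv (k = 7.20 × 10⁻⁶ s⁻¹)

The excess eP already stood at 49.4% at 5.00 min. The flask's own end, 64.7% of Xi and Qi over 34% of Ux, gives a pace of 0.0789 min⁻¹. Now carry elm's pace to the neighbour charged with 66 mM of Ux, where m is 2.20, so Xi and Qi are the short ones. The closed form gives c = 87.1%, and that neighbour stands at 88.2%.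

Readings and results stem from a simulated flask on assumed constants; the scatter is artificial.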